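**Retrosynthetic overview**
1. Target 20 ⇐ aryl silyl ether 19 ⇐ 18 by NBS/H2O bromohydrin formation on the 10E-olefin (sets C10, C11).
2. 18 ⇐ 19-membered macrolide 17 by transannular bromonium–olefin cyclisation (C2–C7 bond; builds the cyclohexene and contracts the lactone to 15 members; sets C2, C6, C7).
3. 17 ⇐ 14 by a macrocyclising intramolecular Diels–Alder benzannulation (silyloxy diene + propiolate ester): the benzoate ring and the macrolactone form in one cycloaddition.
4. 14 ⇐ propiolic acid + 4-methoxybut-3-en-2-one + triol 8; 8 ⇐ C12–C13 alkylation of 12-bromofarnesyl acetate with the sulfonyl carbanion made from methyl (S)-glycidate (the only bought stereocentre, C14).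
5. Ring order: benzene ring and 19-membered lactone together (cycloaddition), then cyclohexene ring with the 15-membered lactone (transannular cyclisation).

Assumption: terpenoid numbering is used throughout (C1 = benzylic CH2, C2–C7 = cyclohexene ring, C14 = lactone carbinol carbon, C16 = isopropenyl CH2), in which the target is 2R,6S,7S,10R,11S,14S; methyl (S)-glycidate is taken as a cheap commercial chiral building block.

**Route**

Step 1
Reactants: 1 (2E,6E)-farnesyl acetate
Product: 2 (2E,6E,10E)-12-hydroxy-3,7,11-trimethyldodeca-2,6,10-trien-1-yl acetate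
Conditions: SeO2 (cat.), t-BuOOH, salicylic acid (cat.), CH2Cl2, 0 °C to rt
Reagents that add atoms: tert-butyl hydroperoxide, CC(C)(C)OO
Why: SeO2-catalysed allylic oxidation (ene reaction then [2,3]-sigmatropic shift) attacks only the (E)-methyl of the terminal trisubstituted olefin, giving the 10E-allylic alcohol without creating a stereocentre.

Step 2
Reactants: 2 (2E,6E,10E)-12-hydroxyfarnesyl acetate
Product: 3 (2E,6E,10E)-12-bromo-3,7,11-trimethyldodeca-2,6,10-trien-1-yl acetate
Conditions: CBr4, PPh3, CH2Cl2, 0 °C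
Reagents that add atoms: carbon tetrabromide, BrC(Br)(Br)Br
Why: Appel bromination of the primary allylic alcohol is neutral and leaves the acetate and the olefin geometries untouched.

Step 3
Reactants: 4 methyl (2S)-oxirane-2-carboxylate (methyl (S)-glycidate)
Product: 5 methyl (2R)-2-hydroxy-3-(phenylsulfonyl)propanoate
Conditions: PhSO2Na, AcOH (1 equiv), DMF, 60 °C
Reagents that add atoms: sodium benzenesulfinate, [Na+].[O-]S(=O)c1ccccc1
Why: SN2 epoxide opening by the soft sulfinate (S-alkylation) occurs at the unhindered C3 and does not touch the bought stereocentre (future C14; the descriptor changes only by priority).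

Step 4
Reactants: 5 methyl (2R)-2-hydroxy-3-(phenylsulfonyl)propanoate
Product: 6 (2R)-3-methyl-1-(phenylsulfonyl)butane-2,3-diol
Conditions: MeMgBr (5 equiv), THF, −78 to 0 °C; aq. NH4Cl
Reagents that add atoms: methylmagnesium bromide, C[Mg]Br
Why: Double Grignard addition to the ester builds the C15 dimethyl carbinol (masked isopropenyl group) without involving the stereocentre.

Step 5
Reactants: 3 (2E,6E,10E)-12-bromofarnesyl acetate; 6 (2R)-3-methyl-1-(phenylsulfonyl)butane-2,3-diol
Product: 7 (2E,6E,10E,14R)-14,15-dihydroxy-3,7,11,15-tetramethyl-13-(phenylsulfonyl)hexadeca-2,6,10-trien-1-yl acetate (both C13 epimers)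
Conditions: 6, n-BuLi (3.1 equiv), THF/DMPU, −78 to −20 °C; then 3, −78 °C; aq. NH4Cl
Reagents that add atoms: none
Why: SN2 C-alkylation of the sulfonyl-stabilised carbanion of the trilithiated diol sulfone (the β-oxido groups cannot be eliminated) by the allylic bromide forms C12–C13 faster than any attack on the acetate at −78 °C.

Step 6
Reactants: 7 sulfone diol acetate
Product: 8 (2E,6E,10E,14S)-3,7,11,15-tetramethylhexadeca-2,6,10-triene-1,14,15-triol
Conditions: Na(Hg) (6%), Na2HPO4, MeOH/THF, −20 °C; then K2CO3 (cat.), MeOH, rt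
Reagents that add atoms: none
Why: Reductive desulfonylation (single-electron C–S cleavage) followed by methanolysis of the acetate removes the C13 auxiliary group and frees O1 without touching C14 or the olefins.

Step 7
Reactants: 8 triol
Product: 9 (2E,6E,10E,14S)-1-bromo-3,7,11,15-tetramethylhexadeca-2,6,10-triene-14,15-diol
Conditions: NBS, Me2S, CH2Cl2, −20 to 0 °C
Reagents that add atoms: N-bromosuccinimide, O=C1CCC(=O)N1Br
Why: Corey–Kim halogenation via the alkoxysulfonium salt converts only the allylic primary alcohol, while the saturated secondary and tertiary hydroxyls are returned unchanged on work-up.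

Step 8
Reactants: 9 allylic bromide diol; 10 (3E)-4-methoxybut-3-en-2-one
Product: 11 (1E,6E,10E,14E,18S)-18,19-dihydroxy-1-methoxy-7,11,15,19-tetramethylicosa-1,6,10,14-tetraen-3-one
Conditions: 10 (3 equiv), lithium diisopropylamide (3 equiv), THF, −78 °C; then 9, DMPU, −78 to −40 °C
Reagents that add atoms: none
Why: Kinetic α′-deprotonation of the vinylogous ester and SN2 alkylation (Stork–Danheiser-type) attach the four-carbon diene precursor to C1; the enolate is too weak a base to deprotonate the diol.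

Step 9
Reactants: 11 methoxy enone diol; 12 prop-2-ynoic acid (propiolic acid)
Product: 13 (3S,6E,10E,14E,19E)-2-hydroxy-20-methoxy-2,6,10,14-tetramethyl-18-oxoicosa-6,10,14,19-tetraen-3-yl prop-2-ynoate
Conditions: DCC, DMAP (cat.), CH2Cl2, −20 to 0 °C
Reagents that add atoms: none
Why: Steglich esterification acylates the secondary C14 hydroxyl with retention (the tertiary C15 hydroxyl is inert), placing the dienophile on O14.

Step 10
Reactants: 13 propiolate tertiary alcohol
Product: 14 (3S,6E,10E,14E,19E)-20-methoxy-2,6,10,14-tetramethyl-18-oxoicosa-1,6,10,14,19-pentaen-3-yl prop-2-ynoate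
Conditions: Burgess reagent, benzene, 50 °C
Reagents that add atoms: none
Why: Burgess syn-elimination of the tertiary alcohol gives the isopropenyl group, because the only other β-hydrogen sits on the ester-bearing C14 and would give a disfavoured enol ester.

Step 11
Reactants: 14 methoxy enone propiolate
Product: 17 (14S)-19-membered macrolide aryl TBS ether, via silyloxy diene 15 (not isolated), via Diels–Alder cycloadduct 16 (not isolated)
Conditions: TBSOTf, i-Pr2NEt, CH2Cl2, −78 to 0 °C; then toluene (0.5 mM, BHT), 110 °C; then PPTS (cat.), rt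
Reagents that add atoms: tert-butyldimethylsilyl triflate, CC(C)(C)[Si](C)(C)OS(=O)(=O)C(F)(F)F
Why: Soft enolisation gives the Danishefsky-type (Z)-silyloxy diene, whose intramolecular Diels–Alder reaction with the propiolate (nucleophilic diene terminus to the alkyne β-carbon) and loss of methanol forms the 4-silyloxybenzoate ring and the 19-membered lactone in one operation, with no new stereocentre.

Step 12
Reactants: 17 19-membered macrolide aryl TBS ether
Product: 18 (2R,6S,7S,10E,14S)-6-bromo bicyclic 15-membered macrolide aryl TBS ether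
Conditions: 2,4,4,6-tetrabromocyclohexa-2,5-dienone (TBCO), MeNO2, −20 to 0 °C
Reagents that add atoms: 2,4,4,6-tetrabromocyclohexa-2,5-dienone, O=C1C(Br)=CC(Br)(Br)C=C1Br
Why: In this transannular bromonium-initiated cation–olefin cyclisation (chair transition state), Br+ adds to C6, C7 is attacked by C2 of the 2E-olefin and the C3 cation loses H4; anti addition across the two E-olefins fixes the all-cis 2,6,7 relationship, and the C14 stereocentre is expected to select the olefin face through the folded macrocycle.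

Step 13
Reactants: 18 6-bromo macrolide aryl TBS ether
Product: 19 (2R,6S,7S,10R,11S,14S)-6,10-dibromo-11-hydroxy macrolide aryl TBS ether
Conditions: NBS, THF/H2O (4:1), 0 °C
Reagents that add atoms: N-bromosuccinimide, O=C1CCC(=O)N1Br; water, O
Why: In this bromohydrin formation Br+ adds to C10 from the exposed outer face of the 15-membered ring and water opens anti at the tertiary C11 (Markovnikov), giving the 10R,11S pair from the E-olefin; the ring olefin is shielded by the C2 and C7 substituents and the isopropenyl group is deactivated by the allylic ester.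

Step 14
Reactants: 19 dibromo hydroxy macrolide aryl TBS ether
Product: 20 CNP0213075.1 (target)
Conditions: HF·pyridine, THF/pyridine, 0 °C
Reagents that add atoms: none
Why: Fluoride cleavage of the aryl silyl ether under mildly acidic conditions frees the phenol without base, so the bromohydrin does not close to an epoxide and the lactone and bromides survive.

**Compound list**
1 | (2E,6E)-farnesyl acetate [(2E,6E)-3,7,11-trimethyldodeca-2,6,10-trien-1-yl acetate] | CC(=O)OC/C=C(\C)CC/C=C(\C)CCC=C(C)C | starting material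
2 | (2E,6E,10E)-12-hydroxy-3,7,11-trimethyldodeca-2,6,10-trien-1-yl acetate | CC(=O)OC/C=C(\C)CC/C=C(\C)CC/C=C(\C)CO | intermediate
3 | (2E,6E,10E)-12-bromo-3,7,11-trimethyldodeca-2,6,10-trien-1-yl acetate | CC(=O)OC/C=C(\C)CC/C=C(\C)CC/C=C(\C)CBr | intermediate
4 | methyl (2S)-oxirane-2-carboxylate | COC(=O)[C@@H]1CO1 | starting material
5 | methyl (2R)-2-hydroxy-3-(phenylsulfonyl)propanoate | COC(=O)[C@@H](O)CS(=O)(=O)c1ccccc1 | intermediate
6 | (2R)-3-methyl-1-(phenylsulfonyl)butane-2,3-diol | CC(C)(O)[C@@H](O)CS(=O)(=O)c1ccccc1 | intermediate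
7 | (2E,6E,10E,14R)-14,15-dihydroxy-3,7,11,15-tetramethyl-13-(phenylsulfonyl)hexadeca-2,6,10-trien-1-yl acetate (C13 epimers) | CC(=O)OC/C=C(\C)CC/C=C(\C)CC/C=C(\C)CC(S(=O)(=O)c1ccccc1)[C@H](O)C(C)(C)O | intermediate
8 | (2E,6E,10E,14S)-3,7,11,15-tetramethylhexadeca-2,6,10-triene-1,14,15-triol | OC/C=C(\C)CC/C=C(\C)CC/C=C(\C)CC[C@H](O)C(C)(C)O | intermediate
9 | (2E,6E,10E,14S)-1-bromo-3,7,11,15-tetramethylhexadeca-2,6,10-triene-14,15-diol | BrC/C=C(\C)CC/C=C(\C)CC/C=C(\C)CC[C@H](O)C(C)(C)O | intermediate
10 | (3E)-4-methoxybut-3-en-2-one | CO/C=C/C(C)=O | starting material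
11 | (1E,6E,10E,14E,18S)-18,19-dihydroxy-1-methoxy-7,11,15,19-tetramethylicosa-1,6,10,14-tetraen-3-one | CO/C=C/C(=O)CC/C=C(\C)CC/C=C(\C)CC/C=C(\C)CC[C@H](O)C(C)(C)O | intermediate
12 | prop-2-ynoic acid (propiolic acid) | OC(=O)C#C | starting material
13 | (3S,6E,10E,14E,19E)-2-hydroxy-20-methoxy-2,6,10,14-tetramethyl-18-oxoicosa-6,10,14,19-tetraen-3-yl prop-2-ynoate | CO/C=C/C(=O)CC/C=C(\C)CC/C=C(\C)CC/C=C(\C)CC[C@H](OC(=O)C#C)C(C)(C)O | intermediate
14 | (3S,6E,10E,14E,19E)-20-methoxy-2,6,10,14-tetramethyl-18-oxoicosa-1,6,10,14,19-pentaen-3-yl prop-2-ynoate | CO/C=C/C(=O)CC/C=C(\C)CC/C=C(\C)CC/C=C(\C)CC[C@H](OC(=O)C#C)C(C)=C | intermediate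
15 | (3S,6E,10E,14E,17Z,19E)-18-(tert-butyldimethylsilyloxy)-20-methoxy-2,6,10,14-tetramethylicosa-1,6,10,14,17,19-hexaen-3-yl prop-2-ynoate | CO/C=C/C(O[Si](C)(C)C(C)(C)C)=C/C/C=C(\C)CC/C=C(\C)CC/C=C(\C)CC[C@H](OC(=O)C#C)C(C)=C | intermediate
16 | Diels–Alder cycloadduct: (14S)-19-membered lactone fused to a cyclohexa-1,4-diene bearing OMe on the sp3 carbon next to the ester-bearing carbon and OTBS on the enol ether carbon (diastereomers at the two new sp3 ring carbons) | C=C(C)[C@@H]1CC/C(C)=C/CC/C(C)=C/CC/C(C)=C/CC2C=C(C(=O)O1)C(OC)C=C2O[Si](C)(C)C(C)(C)C | intermediate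
17 | (14S)-19-membered macrolide: 1,14-lactone of 4-(tert-butyldimethylsilyloxy)-3-[(2E,6E,10E,14S)-14-hydroxy-3,7,11,15-tetramethylhexadeca-2,6,10,15-tetraen-1-yl]benzoic acid | C=C(C)[C@@H]1CC/C(C)=C/CC/C(C)=C/CC/C(C)=C/Cc2cc(ccc2O[Si](C)(C)C(C)(C)C)C(=O)O1 | intermediate
18 | (2R,6S,7S,10E,14S)-6-bromo macrolide aryl TBS ether: C2–C7 bond closed to a 1-methylcyclohexene (C3=C4), Br on C6 cis to the C7 methyl and to the C2 benzylic CH2, 10E-olefin and isopropenyl retained, 15-membered lactone | C=C(C)[C@@H]1CC/C(C)=C/CC[C@@]2(C)[C@H](Cc3cc(ccc3O[Si](C)(C)C(C)(C)C)C(=O)O1)C(C)=CC[C@@H]2Br | intermediate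
19 | (2R,6S,7S,10R,11S,14S)-6,10-dibromo-11-hydroxy macrolide aryl TBS ether (TBS ether of the target) | C=C(C)[C@@H]1CC[C@](C)(O)[C@H](Br)CC[C@@]2(C)[C@H](Cc3cc(ccc3O[Si](C)(C)C(C)(C)C)C(=O)O1)C(C)=CC[C@@H]2Br | intermediate
20 | CNP0213075.1, (2R,6S,7S,10R,11S,14S) | C=C(C)[C@@H]1CC[C@](C)(O)[C@H](Br)CC[C@@]2(C)[C@H](Cc3cc(ccc3O)C(=O)O1)C(C)=CC[C@@H]2Br | target

**Step count and risks**
Total steps: 14. Longest linear sequence: 12 (steps 1, 2, 5–14 from farnesyl acetate; the glycidate branch, steps 3–14, is also 12).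

Step 11 (macrocyclising Diels–Alder benzannulation) may give oligomers, or the silyloxy diene may decompose during the long, dilute heating. The fallback makes the arene–C1 bond and the lactone separately. It sets out from 9: ortho-C-alkylation of the sodium phenoxide of methyl 4-hydroxybenzoate (NaH, toluene, 60 °C) with bromide 9 gives methyl 4-hydroxy-3-[(2E,6E,10E,14S)-14,15-dihydroxy-3,7,11,15-tetramethylhexadeca-2,6,10-trien-1-yl]benzoate F1. TBSCl/imidazole (DMF, 0 °C) silylates only the phenol to give the aryl silyl ether F2. Me3SnOH (1,2-dichloroethane, 80 °C) cleaves the methyl ester to the seco acid F3. Yamaguchi macrolactonisation (2,4,6-trichlorobenzoyl chloride, Et3N, then DMAP, toluene, high dilution) on the secondary C14 hydroxyl gives the C15-hydroxy macrolide F4, and Burgess dehydration of F4 comes back to the route at 17.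

Step 12 (transannular bromocyclisation) is the least predictable step. Br+ may start at the 10,11-olefin instead of the 6,7-olefin, the macrocycle may present the wrong olefin face, or the C3 cation may eliminate to the exocyclic olefin. The fallback replaces bromonium by a bulkier, reversibly complexing electrophile. It sets out from 17: Hg(OTf)2·PhNMe2 (MeNO2, −20 °C), then aqueous NaBr, gives the C6-bromomercurio analogue of 18 F5. Brominative demercuration (Br2, LiBr, pyridine, O2, 0 °C) with retention then comes back at 18.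

Step 13 (bromohydrin) depends on which face of the 10E-olefin the macrocycle exposes, and on selectivity over the ring olefin. The fallback is stereocomplementary because it puts oxygen, not bromine, on the exposed face. It sets out from 18: dimethyldioxirane (acetone, −40 °C) gives the (10S,11S)-10,11-epoxide of 18 F6, and Li2NiBr4 (THF, 0 °C) opens it by SN2 at the secondary C10 with inversion, coming back at 19.

Further compounds
F1 | step 11 | methyl 4-hydroxy-3-[(2E,6E,10E,14S)-14,15-dihydroxy-3,7,11,15-tetramethylhexadeca-2,6,10-trien-1-yl]benzoate | COC(=O)c1ccc(O)c(C/C=C(\C)CC/C=C(\C)CC/C=C(\C)CC[C@H](O)C(C)(C)O)c1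
F2 | step 11 | methyl 4-(tert-butyldimethylsilyloxy)-3-[(2E,6E,10E,14S)-14,15-dihydroxy-3,7,11,15-tetramethylhexadeca-2,6,10-trien-1-yl]benzoate | COC(=O)c1ccc(O[Si](C)(C)C(C)(C)C)c(C/C=C(\C)CC/C=C(\C)CC/C=C(\C)CC[C@H](O)C(C)(C)O)c1
F3 | step 11 | 4-(tert-butyldimethylsilyloxy)-3-[(2E,6E,10E,14S)-14,15-dihydroxy-3,7,11,15-tetramethylhexadeca-2,6,10-trien-1-yl]benzoic acid | OC(=O)c1ccc(O[Si](C)(C)C(C)(C)C)c(C/C=C(\C)CC/C=C(\C)CC/C=C(\C)CC[C@H](O)C(C)(C)O)c1
F4 | step 11 | (14S)-19-membered macrolide aryl TBS ether bearing a 2-hydroxypropan-2-yl group on C14 (C15 tertiary alcohol) | CC(C)(O)[C@@H]1CC/C(C)=C/CC/C(C)=C/CC/C(C)=C/Cc2cc(ccc2O[Si](C)(C)C(C)(C)C)C(=O)O1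
F5 | step 12 | C6-bromomercurio analogue of 18 (HgBr in place of the C6 bromine, same configuration) | C=C(C)[C@@H]1CC/C(C)=C/CC[C@@]2(C)[C@H](Cc3cc(ccc3O[Si](C)(C)C(C)(C)C)C(=O)O1)C(C)=CC[C@@H]2[Hg]Br
F6 | step 13 | (10S,11S)-10,11-epoxide of 18 | C=C(C)[C@@H]1CC[C@]3(C)O[C@H]3CC[C@@]2(C)[C@H](Cc4cc(ccc4O[Si](C)(C)C(C)(C)C)C(=O)O1)C(C)=CC[C@@H]2Br
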